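The easy step is the feed: over 30 min of dosing, the charge goes in at a fractional rate of 0.0333 /min. Whatever has gone in and no longer stands as starting material is consumed. I have to choose the next programme, and that subtraction gives me what I need for the choice.

| setting | south-west | north-east | autumn | summer |
|---|---|---|---|---|
| starting material | 0.080 M (fed, over 30 min) | 0.32 M (fed, over 30 min) | 0.16 M (fed, over 30 min) | 0.16 M (fed, over 30 min) |
| coupling partner | 0.32 M | 0.32 M | 0.320 M | 0.320 M |
| temperature | 10 °C | 32 °C |  |  |
| remark | run made earlier | run made earlier | at 0 °C until 10 min, from then on at 40 °C | at 0 °C throughout |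
| time |  |  | 30 min | 20 min |

| run | time / min | product / % | starting material / % |
|---|---|---|---|
| south-west | 4.00 | 1.5 | 9.4 |
| south-west | 8.00 | 5.4 | 14.3 |
| south-west | 12.0 | 9.8 | 16.8 |
| south-west | 15.0 | 13.1 | 17.4 |
| north-east | 1.33 | 2.3 | 0.1 |
| north-east | 2.50 | 3.4 | 0.8 |
| north-east | 4.00 | 5.9 | 0.9 |
| north-east | 5.00 | 7.5 | 0.2 |

(each reading ± 0.5 percentage points)

- which of the two ends with the higher amount of product, in percent of the starting material charged ("neither" if they lie within 2 percentage points) (autumn / summer / neither)
- product at the end, in percent of the starting material charged, autumn
- product at the end, in percent of the starting material charged, summer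

- percentages count the whole charge, also what has not yet gone in

I carry one quantity, the product share: product formed per starting material consumed, which is the selectivity of the whole sequence. In south-west at 15.0 min, half of the charge is in and 17.4% stands, so 32.6% is consumed. The 13.1% of product makes a share of 40.2%. In north-east at 5.00 min, 16.5% is consumed and the share reads 45.5%.

The share turns consumption into product, so I still need the consumption. Starting material in south-west has almost stopped rising by 15.0 min, so its loss balances the feed, and I read a first-order constant of 0.192 /min. North-east stands near 0.500%, a reading no larger than its scatter, which gives a loose 6.67 /min. Extrapolating the logarithm of these two readings linearly in temperature down to 0 °C, outside the range of both runs, I get a rough 0.0382 /min.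

I then reckon that summer holds 46.6% of starting material at 20 min, so 20.0% is consumed. At the south-west share that is 8.05% of product. For autumn I reckon 27.7% at its change of temperature. A half-life of 0.104 min at the north-east constant is far shorter than the remaining 20.0 min, so I take this accumulation and the later feed as consumed, bar about 0.500%. Applying the north-east share to that whole consumption, I reckon 45.3% for autumn, well above my summer figure, and I would charge autumn.

The forecast names autumn, with 47% for autumn and 6.8% for summer, a summer figure lower than mine, and holds that “Selectivity therefore rises gently with temperature”. The flasks give autumn, with 45.7% for autumn and 8.43% for summer.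

    coupling partner + intermediate B ⇌ intermediate C (K = 3.50 /M, k = 0.0120 /M/s, Ea = 63.0 kJ/mol, ΔH = −25.0 kJ/mol)
    starting material ⇌ intermediate A (K = 0.920, k = 5.90 × 10⁻⁴ /s, Ea = 92.0 kJ/mol, ΔH = 14.0 kJ/mol)
    coupling partner ⇌ dormant form (K = 2.10, k = 0.00100 /s, Ea = 87.0 kJ/mol, ΔH = −80.0 kJ/mol)
    starting material → product (k = 2.50 × 10⁻⁴ /s, Ea = 93.0 kJ/mol)
    intermediate B ⇌ intermediate D (K = 1.10, k = 4.50 × 10⁻⁴ /s, Ea = 78.0 kJ/mol, ΔH = −61.0 kJ/mol)
    intermediate B → decomposed reagent (k = 0.00210 /s, Ea = 70.0 kJ/mol)
    intermediate A → product (k = 2.10 × 10⁻⁴ /s, Ea = 90.0 kJ/mol)
    intermediate A → intermediate B (k = 0.00140 /s, Ea = 86.0 kJ/mol)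
    (constants at 0 °C)

In summer, starting material leaves for intermediate A 2.4 times as fast (forward rate alone) as straight for product at 20.0 min, and at 6.04 min intermediate A leaves for intermediate B 6.7 times as fast as for product. The product share comes out at 37.3% in summer, with 8.21% standing as intermediate A, and at 45.9% in autumn. Summer repeated at 15 °C holds 9.61% of starting material at 20.0 min, and the south-west and north-east shares turn that consumption into 22.9% and 26.0% of product, against 25.3% from that flask.

(The earlier runs and the new flask come from a simulation on assumed constants; scatter was added.)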